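Spring lost 17.3 mM of substrate in 10.0 min on a charge of 8.9 mM reagent, more substrate than there was reagent to take it. So substrate has a way out that spends no reagent, and I don't expect larch to spend its full charge.

| flask | substrate | reagent | remark | time |
|---|---|---|---|---|
| spring | 20 mM | 8.9 mM | run made earlier |  |
| noon | 20 mM | 45 mM | run made earlier |  |
| larch | 20 mM | 60.0 mM |  | 15 min |
| birch | 20 mM | 16.0 mM |  | 15 min |

| run | time / min | bis adduct / % | triple product / % | substrate / % |
|---|---|---|---|---|
| spring | 0.833 | 0 | 0 | 69.6 |
| spring | 1.50 | 0.8 | 0 | 56.2 |
| spring | 3.00 | 1.6 | 0.4 | 37.2 |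
| spring | 6.00 | 2.2 | 0.4 | 21.1 |
| spring | 10.0 | 3.2 | 0.9 | 13.7 |
| noon | 2.00 | 6.8 | 2.0 | 33.1 |
| noon | 4.00 | 13.5 | 8.9 | 17.3 |
| noon | 6.00 | 14.3 | 16.5 | 10.5 |
| noon | 8.00 | 12.4 | 23.0 | 6.9 |
| noon | 10.0 | 12.7 | 29.7 | 4.9 |

(standard deviation of a reading: 0.5 percentage points)

- which of these holds the largest part of the substrate at the end of larch (substrate / bis adduct / single product / triple product)
- which of these holds the largest part of the substrate at the end of birch (substrate / bis adduct / single product / triple product)
- amount of bis adduct at the end of larch, in percent of the substrate charged

- a reading or a percentage of triple product counts all its forms, free or not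

I follow bis adduct through larch with one clock. In noon, triple product gains 13 percentage points in 4.00 min while bis adduct reads about 13.1%, a turnover of 0.251 min⁻¹. Reagent at 8.00 min is at most 26.2 mM, single product being uncounted. Dividing gives 0.160 M⁻¹ s⁻¹, the bis turnover constant: turnover per unit of reagent, pseudo-first-order at any one c(reagent). The half-life of bis adduct is ln(2) over this constant times c(reagent).

In the first instants of larch, c(reagent) is 60.0 mM, so the half-life is 1.21 min. In the middle it rises to a crest; noon's highest reading is 14.3%. Towards the end I take c(reagent) as half its charge, as noon has put half of its own into bis adduct and triple product by 10.0 min. The half-life is then 2.41 min, and the second half of larch holds 3.11 of them. Unfed, that crest would fall to 1.65%. Single product feeds it, so I commit to a figure between this and noon's 13.1%.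

The forecast says triple product for larch, single product for birch (“single product should clearly dominate”), and 10% bis adduct, within 6% to 15%.

Larch ends with triple product largest at 54.6%, birch with single product largest at 14.0%, and bis adduct in larch stands at 5.93%.

    2 substrate → homo dimer (k = 0.190 M⁻¹ s⁻¹)
    crystals ⇌ triple product, rate k2*(cs2 - [triple product]) while solid is left; crystals form when [triple product] > cs2 (solubility = 2.10 mM, k = 0.300 s⁻¹)
    reagent + single product → bis adduct (k = 0.130 M⁻¹ s⁻¹)
    reagent + bis adduct → triple product (k = 0.170 M⁻¹ s⁻¹)
    substrate + reagent → single product (k = 0.120 M⁻¹ s⁻¹)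

At that end larch keeps 40.1% of its reagent, so the clock reads 3.00 min, still shorter than the 15 min of the run.

In the neighbour flask, larch read at 6.0 min, reagent stands at 56.5% and bis adduct at 14.7%. The constant then gives a half-life of 2.13 min and about 9.6 points of triple product since the reading at 4.0 min. The computed gain is 11 points.

The numbers in the tables stem from a simulated flask from invented constants, and the scatter is random.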